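**Strategy.** Ring C (O1–C2–C3–C4–C4a–C8a) is opened at C2–C3 and O1–C8a. C2 and O1 then are the carbonyl group of veratraldehyde, and C3–C4–C4a–C8a is an ortho-fluoroaryl enol silane: a formal hetero-[4+2] annulation. The step exploits the C4 ketone, which makes C3 nucleophilic and C8a of ring A electrophilic. In one flask a catalytic asymmetric Mukaiyama aldol forms C2–C3 and sets C2 (S); fluoride then frees the alkoxide, which closes O1–C8a by intramolecular SNAr. The precursor carries the geranyl group on O5, put there with geraniol as an SNAr nucleophile; a final clay-promoted [1,3] shift moves it to C6 and unmasks the 5-OH.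

Key step: step 4

Remarks on the chemistry:
- Flavanone numbering (O1, C2, C3, C4, C4a, C5–C8, C8a) is used for all compounds, open-chain ones included.
- The stereocentre C2 of the target is S. The aldol stage must therefore add to the Si face of the aldehyde, and the antipode of the chiral catalyst is chosen to do so.
- The chiral bisphosphoramide of step 4 is the pentane-1,5-diyl-linked dimer of the cyclic N-methylphosphoramide of N,N'-dimethyl-1,1'-binaphthyl-2,2'-diamine, SMILES CN(CCCCCN(C)P1(=O)N(C)c2ccc3ccccc3c2-c2c(N1C)ccc1ccccc21)P1(=O)N(C)c2ccc3ccccc3c2-c2c(N1C)ccc1ccccc21.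

Step 1
Reactants: 1 3,5-difluoroanisole
Product: 4 1-(2,6-difluoro-4-methoxyphenyl)ethan-1-one, via aryllithium 2 (not isolated), via lithium hemiaminal adduct 3 (not isolated)
Conditions: n-BuLi, THF, −78 °C; MeC(O)N(OMe)Me, −78 °C; aq. HCl
Reagents that add atoms: N-methoxy-N-methylacetamide, CC(=O)N(C)OC
Why: Directed ortho-metalation removes the most acidic proton, between the two fluorines; the aryllithium is stable at −78 °C, and acylation by the Weinreb amide should stop at the ketone through the chelated tetrahedral adduct.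

Step 2
Reactants: 4 1-(2,6-difluoro-4-methoxyphenyl)ethan-1-one; 5 geraniol
Product: 7 1-(2-{[(2E)-3,7-dimethylocta-2,6-dien-1-yl]oxy}-6-fluoro-4-methoxyphenyl)ethan-1-one, via sodium geranyloxide 6 (not isolated)
Conditions: NaH, THF, 0 → 23 °C
Reagents that add atoms: none
Why: Nucleophilic aromatic substitution (SNAr) of a fluorine ortho to the acetyl group through a carbonyl-stabilised Meisenheimer complex; the two fluorines are equivalent and the first alkoxy group should slow a second substitution.

Step 3
Reactants: 7 1-(2-{[(2E)-3,7-dimethylocta-2,6-dien-1-yl]oxy}-6-fluoro-4-methoxyphenyl)ethan-1-one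
Product: 9 {[1-(2-{[(2E)-3,7-dimethylocta-2,6-dien-1-yl]oxy}-6-fluoro-4-methoxyphenyl)ethenyl]oxy}trimethylsilane, via lithium enolate 8 (not isolated)
Conditions: LiN(iPr)2, THF, −78 °C; TMSCl, −78 → 0 °C; non-aqueous work-up
Reagents that add atoms: chlorotrimethylsilane, C[Si](C)(C)Cl
Why: Kinetic deprotonation of the only enolisable position and O-silylation (silyl enol ether formation).

Step 4
Reactants: 9 {[1-(2-{[(2E)-3,7-dimethylocta-2,6-dien-1-yl]oxy}-6-fluoro-4-methoxyphenyl)ethenyl]oxy}trimethylsilane; 10 veratraldehyde (3,4-dimethoxybenzaldehyde)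
Product: 13 (2S)-2-(3,4-dimethoxyphenyl)-5-{[(2E)-3,7-dimethylocta-2,6-dien-1-yl]oxy}-7-methoxy-2,3-dihydro-4H-chromen-4-one, via trichlorosilyl aldolate 11 (not isolated), via cesium alkoxide 12 (not isolated)
Conditions: SiCl4 (1.1 equiv), chiral bisphosphoramide (5 mol%), iPr2NEt (10 mol%), CH2Cl2, −78 °C; then CsF (10 equiv), DMF, −78 → 0 °C, same flask
Reagents that add atoms: none
Why: The chiral bisphosphoramide binds SiCl4 to give a cationic trichlorosilyl Lewis acid that activates 10, and enol silane 9 adds through an open transition state to the Si face, forming C2–C3 and the S carbinol as aldolate 11. Fluoride then strips silicon from oxygen (strong Si–F bonds, hexafluorosilicate), and the freed alkoxide 12 attacks C8a, ortho to the C4 ketone, through a carbonyl-stabilised Meisenheimer complex and expels fluoride, so that the whole is a formal hetero-[4+2] annulation. The closest known reaction types are the Lewis-base-catalysed SiCl4 Mukaiyama aldol of aryl methyl ketone enol silanes with aromatic aldehydes, and the addition–elimination SNAr etherification of ortho-fluoroaryl ketones by alkoxides set free from silyl ethers with fluoride. Ring C closes in a 6-exo-trig mode at an aromatic carbon. C2 is set by the catalyst in the aldol stage and is retained because the C2–O1 bond is not touched in the substitution. The step needs enantiofacial control and a ring closure faster than retro-aldol cleavage or dehydration of 12: the low temperature, the weakly coordinated cesium alkoxide in DMF, the irreversible loss of fluoride and the meta position of both alkoxy groups to C8a (no resonance opposition to attack) are meant to secure this, and only one C–F bond is present.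

Step 5
Reactants: 13 (2S)-2-(3,4-dimethoxyphenyl)-5-{[(2E)-3,7-dimethylocta-2,6-dien-1-yl]oxy}-7-methoxy-2,3-dihydro-4H-chromen-4-one
Product: 14 (2S)-2-(3,4-dimethoxyphenyl)-6-[(2E)-3,7-dimethylocta-2,6-dien-1-yl]-5-hydroxy-7-methoxy-2,3-dihydro-4H-chromen-4-one
Conditions: montmorillonite K10 clay (acid-activated aluminosilicate, Al2Si4O10(OH)2·nH2O), CH2Cl2, 0 °C, short contact time
Reagents that add atoms: none
Why: Acid-clay-promoted [1,3] O-to-C shift of an allyl aryl ether through a tight ion pair should deliver C1 of the geranyl group to C6, the only free ortho position of O5; tautomerisation restores ring A with the chelated 5-OH, and C2 and the E olefin take no part.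

**Compound list**
1 | 3,5-difluoroanisole | COc1cc(F)cc(F)c1 | starting material
2 | (2,6-difluoro-4-methoxyphenyl)lithium (not isolated) | [Li]c1c(F)cc(OC)cc1F | intermediate
3 | lithium 1-(2,6-difluoro-4-methoxyphenyl)-1-[methoxy(methyl)amino]ethan-1-olate (not isolated) | CC([O-])(N(C)OC)c1c(F)cc(OC)cc1F.[Li+] | intermediate
4 | 1-(2,6-difluoro-4-methoxyphenyl)ethan-1-one | CC(=O)c1c(F)cc(OC)cc1F | intermediate
5 | geraniol, (2E)-3,7-dimethylocta-2,6-dien-1-ol | OC/C=C(\C)CCC=C(C)C | starting material
6 | sodium geranyloxide (not isolated) | [Na+].[O-]C/C=C(\C)CCC=C(C)C | intermediate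
7 | 1-(2-{[(2E)-3,7-dimethylocta-2,6-dien-1-yl]oxy}-6-fluoro-4-methoxyphenyl)ethan-1-one | CC(=O)c1c(F)cc(OC)cc1OC/C=C(\C)CCC=C(C)C | intermediate
8 | lithium enolate of 7 (not isolated) | [Li+].[O-]C(=C)c1c(F)cc(OC)cc1OC/C=C(\C)CCC=C(C)C | intermediate
9 | {[1-(2-{[(2E)-3,7-dimethylocta-2,6-dien-1-yl]oxy}-6-fluoro-4-methoxyphenyl)ethenyl]oxy}trimethylsilane | C=C(O[Si](C)(C)C)c1c(F)cc(OC)cc1OC/C=C(\C)CCC=C(C)C | intermediate
10 | veratraldehyde, 3,4-dimethoxybenzaldehyde | COc1ccc(C=O)cc1OC | starting material
11 | trichlorosilyl ether of (3S)-3-(3,4-dimethoxyphenyl)-1-(2-{[(2E)-3,7-dimethylocta-2,6-dien-1-yl]oxy}-6-fluoro-4-methoxyphenyl)-3-hydroxypropan-1-one (not isolated) | COc1ccc([C@@H](O[Si](Cl)(Cl)Cl)CC(=O)c2c(F)cc(OC)cc2OC/C=C(\C)CCC=C(C)C)cc1OC | intermediate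
12 | cesium (1S)-1-(3,4-dimethoxyphenyl)-3-(2-{[(2E)-3,7-dimethylocta-2,6-dien-1-yl]oxy}-6-fluoro-4-methoxyphenyl)-3-oxopropan-1-olate (not isolated) | COc1ccc([C@@H]([O-])CC(=O)c2c(F)cc(OC)cc2OC/C=C(\C)CCC=C(C)C)cc1OC.[Cs+] | intermediate
13 | (2S)-2-(3,4-dimethoxyphenyl)-5-{[(2E)-3,7-dimethylocta-2,6-dien-1-yl]oxy}-7-methoxy-2,3-dihydro-4H-chromen-4-one | COc1ccc([C@@H]2CC(=O)c3c(cc(OC)cc3OC/C=C(\C)CCC=C(C)C)O2)cc1OC | intermediate
14 | (2S)-2-(3,4-dimethoxyphenyl)-6-[(2E)-3,7-dimethylocta-2,6-dien-1-yl]-5-hydroxy-7-methoxy-2,3-dihydro-4H-chromen-4-one | COc1ccc([C@@H]2CC(=O)c3c(cc(OC)c(C/C=C(\C)CCC=C(C)C)c3O)O2)cc1OC | target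

**Total step count:** 5. **Longest linear sequence:** 5 steps (1 → 4 → 7 → 9 → 13 → 14).

**Steps most likely to fail**

Step 4 (key step). The free alkoxide may revert by retro-aldol cleavage and recombine without facial control, eroding the enantiomeric purity, or it may dehydrate to the chalcone before the ring closes; the product may also open at C2 under prolonged exposure to fluoride. The fallback sets out from ketone 7 and comes back at 13, and it forms the C2–aryl bond instead. Claisen condensation of 7 with ethyl formate (CCOC=O) and NaH in THF should give the sodium enolate of 3-(2-{[(2E)-3,7-dimethylocta-2,6-dien-1-yl]oxy}-6-fluoro-4-methoxyphenyl)-3-oxopropanal F1. On warming in DMF its enolate oxygen should displace the fluoride by intramolecular SNAr to give 5-{[(2E)-3,7-dimethylocta-2,6-dien-1-yl]oxy}-7-methoxy-4H-chromen-4-one F2. Rhodium-catalysed asymmetric 1,4-addition of (3,4-dimethoxyphenyl)boronic acid (COc1ccc(B(O)O)cc1OC) to F2, with [RhCl(C2H4)2]2, the appropriate antipode of 2,5-diphenylbicyclo[2.2.2]octa-2,5-diene and KOH in dioxane–water, should then give 13.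

Step 5. The migrating geranyl group may go to C8 or to ring B instead of C6, may be lost altogether, or the acid clay may open ring C at the benzylic C2–O1 bond and racemise C2. The fallback sets out from ketone 7 and comes back at 14; it moves the shift to the robust, achiral ketone stage, where the para position is deactivated by fluorine. Montmorillonite K10 clay in CH2Cl2 should convert 7 into 1-{3-[(2E)-3,7-dimethylocta-2,6-dien-1-yl]-6-fluoro-2-hydroxy-4-methoxyphenyl}ethan-1-one F3. NaH and chloromethyl methyl ether (COCCl) should give 1-{3-[(2E)-3,7-dimethylocta-2,6-dien-1-yl]-6-fluoro-4-methoxy-2-(methoxymethoxy)phenyl}ethan-1-one F4. LiN(iPr)2 should give the lithium enolate of F4 F5, and TMSCl the enol silane F6. The two-stage annulation of step 4 with 10 should pass through the trichlorosilyl aldolate F7 and the cesium alkoxide F8 to the 5-O-methoxymethyl flavanone F9. Dilute HCl in methanol at 23 °C should then remove the acetal to give 14.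

Step 2. The alkoxide may enolise the methyl ketone, which stalls the substitution or leads to self-condensation, and a second substitution may follow the first. The fallback sets out from 4 and comes back at 7, with the roles of nucleophile and electrophile exchanged. Hydrolytic SNAr of 4 with KOH in DMSO–water, followed by acidification with HCl, should give 1-(2-fluoro-6-hydroxy-4-methoxyphenyl)ethan-1-one F10; the phenoxide formed deactivates the ring against a second substitution. Williamson O-alkylation of F10 with geranyl bromide (BrC/C=C(\C)CCC=C(C)C) and K2CO3 in acetone should give 7.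

**Further compounds**
F1 | step 4 | sodium enolate of 3-(2-{[(2E)-3,7-dimethylocta-2,6-dien-1-yl]oxy}-6-fluoro-4-methoxyphenyl)-3-oxopropanal | [Na+].[O-]C=CC(=O)c1c(F)cc(OC)cc1OC/C=C(\C)CCC=C(C)C
F2 | step 4 | 5-{[(2E)-3,7-dimethylocta-2,6-dien-1-yl]oxy}-7-methoxy-4H-chromen-4-one | COc1cc(OC/C=C(\C)CCC=C(C)C)c2c(c1)occc2=O
F3 | step 5 | 1-{3-[(2E)-3,7-dimethylocta-2,6-dien-1-yl]-6-fluoro-2-hydroxy-4-methoxyphenyl}ethan-1-one | CC(=O)c1c(F)cc(OC)c(C/C=C(\C)CCC=C(C)C)c1O
F4 | step 5 | 1-{3-[(2E)-3,7-dimethylocta-2,6-dien-1-yl]-6-fluoro-4-methoxy-2-(methoxymethoxy)phenyl}ethan-1-one | CC(=O)c1c(F)cc(OC)c(C/C=C(\C)CCC=C(C)C)c1OCOC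
F5 | step 5 | lithium enolate of F4 | [Li+].[O-]C(=C)c1c(F)cc(OC)c(C/C=C(\C)CCC=C(C)C)c1OCOC
F6 | step 5 | trimethylsilyl enol ether of F4 | C=C(O[Si](C)(C)C)c1c(F)cc(OC)c(C/C=C(\C)CCC=C(C)C)c1OCOC
F7 | step 5 | trichlorosilyl ether of the (3S)-aldol from F6 and 10 | COc1ccc([C@@H](O[Si](Cl)(Cl)Cl)CC(=O)c2c(F)cc(OC)c(C/C=C(\C)CCC=C(C)C)c2OCOC)cc1OC
F8 | step 5 | cesium alkoxide of the (3S)-aldol from F6 and 10 | COc1ccc([C@@H]([O-])CC(=O)c2c(F)cc(OC)c(C/C=C(\C)CCC=C(C)C)c2OCOC)cc1OC.[Cs+]
F9 | step 5 | (2S)-2-(3,4-dimethoxyphenyl)-6-[(2E)-3,7-dimethylocta-2,6-dien-1-yl]-7-methoxy-5-(methoxymethoxy)-2,3-dihydro-4H-chromen-4-one | COc1ccc([C@@H]2CC(=O)c3c(cc(OC)c(C/C=C(\C)CCC=C(C)C)c3OCOC)O2)cc1OC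
F10 | step 2 | 1-(2-fluoro-6-hydroxy-4-methoxyphenyl)ethan-1-one | CC(=O)c1c(F)cc(OC)cc1O
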